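**Retrosynthetic overview**
1. Strongylophorine-8 (24) ⇐ dimethyl ether 22 (cerium oxidation, then dithionite) ⇐ C13 exocyclic alkene 20 (Markovnikov radical hydration sets C13).
2. 20 ⇐ spiro-epoxide 18: trivalent titanium opens the epoxide to the C10 radical, which closes ring B and then ring C (C10–C9, C8–C14); the freed C20 hydroxyl then lactonizes onto the C19 amide.
3. 18 ⇐ ring A ketone 16 ⇐ enol ether 14 (hydrogenation; hydrolysis sets C5).
4. Key step: 14 ⇐ benzamide 12 by auxiliary-controlled Birch reductive methylation; the benzene ring of 3-methoxy-2-methylbenzoic acid becomes ring A and the C4 quaternary centre is set, from which all other centres are relayed.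
5. 12 ⇐ amide 10 + allylic bromide 6 (from 1,4-dimethoxybenzene and geranyl bromide). Ring order: A (arene), B, C, lactone.

Assumption: the (S)-prolinol methyl ether amide is taken to give the C4 configuration shown, by analogy with Schultz's 2-alkylbenzamides; if the sense proves opposite, the (R)-amine is used with no other change.

Numbering and abbreviations: diterpenoid numbering throughout (C4 carries CH3 and the C19 carbonyl; C10 carries C20H2O; C8 and C13 carry CH3; C14 carries C15H2Ar). Ar = 2,5-dimethoxyphenyl; SC = (3E,7E)-9-Ar-3,7-dimethylnona-3,7-dienyl; Xc = (S)-2-(methoxymethyl)pyrrolidin-1-yl.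

**Step 1**
Reactants: 1 1,4-dimethoxybenzene; 2 geranyl bromide
Product: 4 2-geranyl-1,4-dimethoxybenzene, via 2,5-dimethoxyphenyllithium 3 (not isolated)
Conditions: n-BuLi, TMEDA, THF, 0 °C; then 2, −78 °C → rt
Reagents that add atoms: none
Why: Directed ortho-lithiation of the dimethoxyarene followed by SN2 alkylation with the primary allylic bromide, which keeps the E-alkene.

**Step 2**
Reactants: 4 2-geranyl-1,4-dimethoxybenzene
Product: 5 (2E,6E)-8-(2,5-dimethoxyphenyl)-2,6-dimethylocta-2,6-dien-1-ol
Conditions: SeO2 (0.3 equiv), t-BuOOH, salicylic acid (cat.), CH2Cl2, 0 °C → rt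
Reagents that add atoms: selenium dioxide O=[Se]=O; tert-butyl hydroperoxide CC(C)(C)OO
Why: Sharpless catalytic SeO2 allylic oxidation (ene, then 2,3-shift) hydroxylates the terminal E-methyl group of the distal trisubstituted alkene and gives the E-allylic alcohol.

**Step 3**
Reactants: 5 allylic alcohol
Product: 6 2-[(2E,6E)-8-bromo-3,7-dimethylocta-2,6-dienyl]-1,4-dimethoxybenzene
Conditions: PBr3, Et2O, −10 °C
Reagents that add atoms: phosphorus tribromide BrP(Br)Br
Why: Standard conversion of a primary allylic alcohol into the bromide with retention of alkene geometry.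

**Step 4**
Reactants: 7 3-methoxy-2-methylbenzoic acid; 8 (S)-2-(methoxymethyl)pyrrolidine
Product: 10 (S)-1-(3-methoxy-2-methylbenzoyl)-2-(methoxymethyl)pyrrolidine, via 3-methoxy-2-methylbenzoyl chloride 9 (not isolated)
Conditions: (COCl)2, DMF (cat.), CH2Cl2, 0 °C → rt; then 8, Et3N, 0 °C
Reagents that add atoms: none
Why: Acid chloride formation and amide coupling install the chiral auxiliary that later controls the Birch alkylation.

**Step 5**
Reactants: 10 chiral benzamide; 6 allylic bromide
Product: 12 (S)-1-[2-SC-3-methoxybenzoyl]-2-(methoxymethyl)pyrrolidine, via laterally lithiated amide 11 (not isolated)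
Conditions: LiN(i-Pr)2, THF, −78 °C; then 6, −78 → −20 °C
Reagents that add atoms: none
Why: Lateral (benzylic) lithiation of the o-toluamide, whose methyl group is acidified by the amide and flanked by OMe, then SN2 alkylation with the primary allylic bromide; this joins C6 to C7 and completes the carbon skeleton.

**Step 6 (key step)**
Reactants: 12 benzamide
Product: 14 (1S)-3-methoxy-1-methyl-2-SC-cyclohexa-2,5-diene-1-carbonyl-Xc, via potassium amide enolate 13 (not isolated)
Conditions: K (2.4 equiv), NH3/THF, t-BuOH (1 equiv), −78 °C; piperylene; then MeI, −78 °C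
Reagents that add atoms: iodomethane CI
Why: Schultz asymmetric Birch reductive alkylation: only the benzamide ring is reduced at −78 °C with one equivalent of t-BuOH (the dimethoxyphenyl ring and isolated alkenes are not), and the chelated potassium enolate is methylated at C4 on the face away from the CH2OMe arm, which sets the C4 quaternary centre.

**Step 7**
Reactants: 14 cyclohexa-2,5-diene
Product: 15 (1S)-3-methoxy-1-methyl-2-SC-cyclohex-2-ene-1-carbonyl-Xc
Conditions: H2 (1 atm), RhCl(PPh3)3 (5 mol %), PhH, rt
Reagents that add atoms: none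
Why: Homogeneous hydrogenation with RhCl(PPh3)3 reduces only the cis-disubstituted C2=C3 alkene; the tetrasubstituted enol ether and the trisubstituted chain alkenes are inert to this catalyst.

**Step 8**
Reactants: 15 enol ether
Product: 16 (1S,2S)-1-methyl-3-oxo-2-SC-cyclohexane-1-carbonyl-Xc (C5-H cis to the C4 methyl, side chain cis to the amide)
Conditions: 0.5 M HCl, THF, 0 °C
Reagents that add atoms: water O
Why: Enol ether hydrolysis in which the rate-limiting proton transfer to C5 occurs on the face opposite the pseudo-axial C4 amide, so the side chain ends cis to the carbonyl, and the cold dilute acid avoids later enolization of the ketone.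

**Step 9**
Reactants: 16 ketone
Product: 18 spiro-epoxide at C10 (1-oxaspiro[2.5]octane; both C10 epimers), via lithium chlorohydrin alkoxide 17 (not isolated)
Conditions: ClCH2I, MeLi·LiBr, THF, −78 °C → rt
Reagents that add atoms: chloroiodomethane ClCI
Why: Matteson-type homologation: chloromethyllithium made in situ by iodine–lithium exchange adds to the ketone at −78 °C without enolizing C5 and the alkoxide closes to the epoxide; the C10 configuration does not matter because C10 becomes a planar radical in the next step.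

**Step 10**
Reactants: 18 spiro-epoxide
Product: 20 tricyclic 19,20-lactone with C13 exocyclic methylene (4α-CH3; 5α-H; 8β-CH3; 9α-H; 10β-CH2O; 14β-CH2Ar), via hydroxy amide 19 (not isolated)
Conditions: (C5H5)2TiCl2 (2.5 equiv), Mn dust, THF, rt, slow addition of 18; then 1 M HCl, 40 °C
Reagents that add atoms: none
Why: Nugent–RajanBabu epoxide opening by trivalent titanium gives the tertiary C10 radical bearing CH2OTi, which closes ring B and then ring C by two 6-endo additions through chair-like transition states on the E-alkenes (as in titanocene epoxypolyene cyclizations; this sets 10β-CH2O, 9α-H, 8β-CH3 and 14α-H relative to the equatorial C5 chain), the C13 radical is trapped by a second titanium and β-hydride elimination gives the exocyclic alkene, and acid then drives N-to-O acyl transfer between the 1,3-diaxial CH2OH and amide, releasing the auxiliary.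

**Step 11**
Reactants: 20 exocyclic alkene
Product: 22 di-O-methylstrongylophorine-8 (13α-OH; 13β-CH3), via tertiary hydroperoxide 21 (not isolated)
Conditions: Mn(dpm)3 (10 mol %; dpm = 2,2,6,6-tetramethylheptane-3,5-dionate), PhSiH3, O2 (1 atm), i-PrOH/CH2Cl2, 0 °C; then PPh3
Reagents that add atoms: dioxygen O=O
Why: Mukaiyama hydration by hydrogen-atom transfer gives the tertiary C13 radical, which O2 traps on the equatorial α face because the β face is blocked by the syn-axial C8 methyl; this sets 13α-OH/13β-CH3.

**Step 12**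
Reactants: 22 dimethyl ether
Product: 24 strongylophorine-8, via benzoquinone 23 (not isolated)
Conditions: (NH4)2Ce(NO3)6, MeCN/H2O, 0 °C; then aq. Na2S2O4, EtOAc, rt
Reagents that add atoms: water O
Why: Oxidative demethylation of the 1,4-dimethoxyarene by tetravalent cerium gives the p-quinone without touching lactone or tertiary alcohol, and neutral dithionite reduction gives the hydroquinone without acid that could close it onto C13.

**Compound list**
1 | 1,4-dimethoxybenzene | COc1ccc(OC)cc1 | starting material
2 | geranyl bromide | CC(C)=CCC/C(C)=C/CBr | starting material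
3 | 2,5-dimethoxyphenyllithium | [Li]c1cc(OC)ccc1OC | intermediate
4 | 2-geranyl-1,4-dimethoxybenzene | COc1ccc(OC)c(C/C=C(\C)CCC=C(C)C)c1 | intermediate
5 | (2E,6E)-8-(2,5-dimethoxyphenyl)-2,6-dimethylocta-2,6-dien-1-ol | COc1ccc(OC)c(C/C=C(\C)CC/C=C(\C)CO)c1 | intermediate
6 | 2-[(2E,6E)-8-bromo-3,7-dimethylocta-2,6-dienyl]-1,4-dimethoxybenzene | COc1ccc(OC)c(C/C=C(\C)CC/C=C(\C)CBr)c1 | intermediate
7 | 3-methoxy-2-methylbenzoic acid | COc1cccc(C(=O)O)c1C | starting material
8 | (S)-2-(methoxymethyl)pyrrolidine | COC[C@@H]1CCCN1 | starting material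
9 | 3-methoxy-2-methylbenzoyl chloride | COc1cccc(C(=O)Cl)c1C | intermediate
10 | (S)-1-(3-methoxy-2-methylbenzoyl)-2-(methoxymethyl)pyrrolidine | COC[C@@H]1CCCN1C(=O)c1cccc(OC)c1C | intermediate
11 | laterally lithiated amide (ArCH2Li) | COC[C@@H]1CCCN1C(=O)c1cccc(OC)c1C[Li] | intermediate
12 | benzamide carrying the full side chain SC at C5 | COC[C@@H]1CCCN1C(=O)c1cccc(OC)c1CC/C(C)=C/CC/C(C)=C/Cc1cc(OC)ccc1OC | intermediate
13 | potassium amide enolate of the 1,4-dihydro ring | [K+].COC[C@@H]1CCCN1C([O-])=C1C=CCC(OC)=C1CC/C(C)=C/CC/C(C)=C/Cc1cc(OC)ccc1OC | intermediate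
14 | (1S)-3-methoxy-1-methyl-2-SC-cyclohexa-2,5-diene-1-carbonyl-Xc | COC1=C(CC/C(C)=C/CC/C(C)=C/Cc2cc(OC)ccc2OC)[C@@](C)(C(=O)N2CCC[C@H]2COC)C=CC1 | intermediate
15 | (1S)-3-methoxy-1-methyl-2-SC-cyclohex-2-ene-1-carbonyl-Xc | COC1=C(CC/C(C)=C/CC/C(C)=C/Cc2cc(OC)ccc2OC)[C@@](C)(C(=O)N2CCC[C@H]2COC)CCC1 | intermediate
16 | (1S,2S)-1-methyl-3-oxo-2-SC-cyclohexane-1-carbonyl-Xc | O=C1CCC[C@](C)(C(=O)N2CCC[C@H]2COC)[C@@H]1CC/C(C)=C/CC/C(C)=C/Cc1cc(OC)ccc1OC | intermediate
17 | lithium chlorohydrin alkoxide (C10 epimers) | [Li+].[O-]C1(CCl)CCC[C@](C)(C(=O)N2CCC[C@H]2COC)[C@@H]1CC/C(C)=C/CC/C(C)=C/Cc1cc(OC)ccc1OC | intermediate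
18 | C10 spiro-epoxide (C10 epimers) | C1OC12CCC[C@](C)(C(=O)N3CCC[C@H]3COC)[C@@H]2CC/C(C)=C/CC/C(C)=C/Cc1cc(OC)ccc1OC | intermediate
19 | tricyclic 20-hydroxy 19-amide with C13 exocyclic methylene (trans-anti-trans) | C[C@@]12CC[C@@H]3[C@](CO)(CCC[C@]3(C)C(=O)N3CCC[C@H]3COC)[C@H]1CCC(=C)[C@H]2Cc1cc(OC)ccc1OC | intermediate
20 | tricyclic 19,20-lactone with C13 exocyclic methylene | C[C@@]12CC[C@@H]3[C@]4(CCC[C@]3(C)C(=O)OC4)[C@H]1CCC(=C)[C@H]2Cc1cc(OC)ccc1OC | intermediate
21 | 13α-hydroperoxide | C[C@@]12CC[C@@H]3[C@]4(CCC[C@]3(C)C(=O)OC4)[C@H]1CC[C@](C)(OO)[C@H]2Cc1cc(OC)ccc1OC | intermediate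
22 | di-O-methylstrongylophorine-8 | C[C@@]12CC[C@@H]3[C@]4(CCC[C@]3(C)C(=O)OC4)[C@H]1CC[C@](C)(O)[C@H]2Cc1cc(OC)ccc1OC | intermediate
23 | benzoquinone corresponding to the target | C[C@@]12CC[C@@H]3[C@]4(CCC[C@]3(C)C(=O)OC4)[C@H]1CC[C@](C)(O)[C@H]2CC1=CC(=O)C=CC1=O | intermediate
24 | strongylophorine-8 | C[C@@]12CC[C@@H]3[C@]4(CCC[C@]3(C)C(=O)OC4)[C@H]1CC[C@](C)(O)[C@H]2Cc1cc(O)ccc1O | target

**Step count:** 12 steps in total. Longest linear sequence: 11 steps (1, 2, 3, 5, 6, 7, 8, 9, 10, 11, 12).

**Steps most likely to fail and fallbacks**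

Step 10 (radical bicyclization and lactonization). If the titanium-mediated cascade stops early or gives the wrong ring fusion, the cyclization is run cationically from 18 with MeAlCl2 in CH2Cl2 at −78 °C. The C10 cation from the epoxide closes rings B and C, and the C13 cation is captured by the neighbouring methoxy oxygen, with chloride removing the methyl group, to give the methoxychromane hydroxy amide F1. Dilute HCl converts this into the methoxychromane lactone F2. (NH4)2Ce(NO3)6 in aqueous MeCN then opens the 6-methoxychromane oxidatively, keeping the C13–O bond, to give benzoquinone 23, where the route is rejoined.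

Step 8 (C5 configuration on hydrolysis). If proton transfer gives the C5 epimer or a mixture, the hydrogen is delivered to a radical instead. From 15, N-bromosuccinimide in aqueous THF at −78 °C gives the C5 bromo ketone F3. Bu3SnH with Et3B/O2 at −78 °C then reduces it through the planar C5 radical, which takes hydrogen on the face away from the amide under neutral, non-epimerizing conditions, and the route is rejoined at 16.

Step 11 (facial selectivity of the hydration). If the radical hydration gives the wrong C13 epimer, the oxygen is brought in from the arene. From 20, BBr3 in CH2Cl2 (−78 → 0 °C) removes both methyl ethers to give the hydroquinone alkene F4. Under the acid present, its ortho hydroxyl adds to the C13 cation from the open α face to give the trans-fused chromanol F5. (NH4)2Ce(NO3)6 in aqueous MeCN oxidizes the chromanol with ring opening to benzoquinone 23, where the route is rejoined.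

**Further compounds**
F1 | step 10 | methoxychromane hydroxy amide (C13–O–aryl ring closed; 20-OH; 19-amide) | C[C@@]12CC[C@@H]3[C@](CO)(CCC[C@]3(C)C(=O)N3CCC[C@H]3COC)[C@H]1CC[C@]1(C)Oc3ccc(OC)cc3C[C@@H]21
F2 | step 10 | methoxychromane 19,20-lactone | C[C@@]12CC[C@@H]3[C@]4(CCC[C@]3(C)C(=O)OC4)[C@H]1CC[C@]1(C)Oc3ccc(OC)cc3C[C@@H]21
F3 | step 8 | C5 bromo ketone (C5 epimers) | O=C1CCC[C@](C)(C(=O)N2CCC[C@H]2COC)C1(Br)CC/C(C)=C/CC/C(C)=C/Cc1cc(OC)ccc1OC
F4 | step 11 | hydroquinone with C13 exocyclic methylene | C[C@@]12CC[C@@H]3[C@]4(CCC[C@]3(C)C(=O)OC4)[C@H]1CCC(=C)[C@H]2Cc1cc(O)ccc1O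
F5 | step 11 | trans-fused chromanol 19,20-lactone | C[C@@]12CC[C@@H]3[C@]4(CCC[C@]3(C)C(=O)OC4)[C@H]1CC[C@]1(C)Oc3ccc(O)cc3C[C@@H]21
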